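At early times I see each flask as one first-order loss of starting material to target, and I ask how many lifetimes of that step fit into the time.

| setting | Monday's | Friday's | Thursday's |
|---|---|---|---|
| starting material | 0.050 M | 0.050 M | 0.050 M |
| protic impurity | 1.00 mM | 1.00 mM | 1.00 mM |
| temperature | 40 °C | 15 °C | −10 °C |
| time | 30 min | 30 min | 30 min |

* the best flask by amount of target, in percent of the starting material charged; "all alike" if 1.5 percentage points covers them all (Monday's / Friday's / Thursday's / all alike)
* amount of target at the end, in percent of the starting material charged, Monday's
* amount of target at the end, in percent of the starting material charged, Friday's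
* amount of target at the end, in percent of the starting material charged, Thursday's

    starting material → target (k1 = 1.1 min⁻¹, Ea1 = 91.0 kJ mol⁻¹)
    starting material → side product (k2 = 0.012 min⁻¹, Ea2 = 87.0 kJ mol⁻¹)
    target ⇌ isomer of the product (K3 = 6.2, k3 = 0.036 min⁻¹, Ea3 = 88.0 kJ mol⁻¹, ΔH3 = −67.0 kJ mol⁻¹)
    starting material + protic impurity → quenched substrate (k4 = 200 L mol⁻¹ min⁻¹, Ea4 = 62.0 kJ mol⁻¹)
    (constants at 40 °C)

- all constants are for 40 °C and move with temperature by the activation energies and enthalpies

Friday's reads 1.59, Monday's 33.0 and Thursday's 0.0431, and this clock, the rate constant of the main step at the flask's temperature times the time, is the number I carry. With the main step by itself, the converted fraction is one minus the exponential of minus the clock: >99.9 % on Monday's, 79.6 % on Friday's and 4.22 % on Thursday's.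

The other steps I first treat as corrections. The protic impurity is the limiting reagent of the quench, and its charge equals a fraction 2.00 % of the starting material. Its own pseudo-first-order clock on Thursday's reads 3.25, far ahead of the main clock, so nearly all of it reacts there, and I take the whole fraction off each flask. The side step takes a share of what reacts, the ratio of its constant to the main one, 1.09 % at 40 °C, and I keep that share for the colder flasks too. Together these leave a factor 96.9 %.

Then comes the isomer, with a clock of its own built the same way. On Thursday's it reads 0.00176, far below one, so I drop it and get 4.09 %. On Friday's it reads 0.0575, and target that is still forming has stood for a fraction one minus converted-over-clock of the time, which gives 74.4 %. On Monday's it reads 1.08, no longer small, so I use the full relaxation toward equilibrium, with the reverse step included, and get 37.3 %. My best flask is Friday's.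

The forecast names Friday's, with 38.2 % for Monday's, 74.6 % for Friday's and 4.15 % for Thursday's, on the ground that “the middle temperature wins”. Its figures differ from mine by 0.92 percentage points on Monday's, 0.21 points on Friday's and 0.061 points on Thursday's.

The simulation gives Friday's as the best flask, with 38.2 % on Monday's, 74.7 % on Friday's and 4.15 % on Thursday's. On Friday's the main clock 1.59 stands above one and the isomer clock 0.0575 far below one, and at 30.0 min that flask holds 19.6 % starting material and 2.74 % isomer of the product beside its target. Thursday's clock, run on to a reading at 2.0 h, becomes 0.172 and gives 15.3 % target, and that reading shows 15.5 %.

The numbers belong to no real substance; the run is a simulation.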